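**Strategy.** Everything rests on disconnecting the fourteen-membered ring (ring methine C1, ring carbons C2–C14) at C1–C14. The adjacent C1(H)/C15(OH) pair, C15 being the exocyclic carbinol carbon with methyl C16 and chain carbon C17, is the anti-opened form of a C1–C15 epoxide; C14 is a bare methylene that can carry a sulfone. One operation, attack of a C14 α-sulfonyl carbanion on epoxide carbon C1, therefore closes the ring, forms C1–C14, fixes C1 by inversion and liberates the C15 alkoxide. The precursor is an acyclic, farnesol-derived all-E triene with a phenylsulfonyl group on C14 and a silyl-protected (2S,3S)-epoxy alcohol (C1, C15, C17) at the other end.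

Key step: step 10

Remark: it is assumed that the (2R,3R)-tartrate ligand [L-(+)] delivers the (2S,3S)-epoxy alcohol from the (E)-2-methylallylic alcohol 12, as it does for geraniol-type substrates; atom numbers C1–C17 follow the ring numbering given in the strategy.

**Step 1**
Reactants: 1 (2E,6E)-farnesol
Product: 2 tert-butyl(dimethyl){[(2E,6E)-3,7,11-trimethyldodeca-2,6,10-trien-1-yl]oxy}silane
Conditions: TBSCl, imidazole, DMF, 0 °C → rt
Reagents that add atoms: tert-butyldimethylsilyl chloride, CC(C)(C)[Si](C)(C)Cl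
Why: Silyl ether formation on the primary allylic alcohol masks it against the oxidation of step 2 and the carbanion of step 4; no stereocentre is involved.

**Step 2**
Reactants: 2 tert-butyl(dimethyl){[(2E,6E)-3,7,11-trimethyldodeca-2,6,10-trien-1-yl]oxy}silane
Product: 3 (2E,6E,10E)-12-[(tert-butyldimethylsilyl)oxy]-2,6,10-trimethyldodeca-2,6,10-trien-1-ol
Conditions: SeO2 (0.1 equiv), t-BuOOH (3 equiv), CH2Cl2, 0 °C → rt
Reagents that add atoms: tert-butyl hydroperoxide, CC(C)(C)OO; selenium dioxide (catalytic oxygen carrier), O=[Se]=O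
Why: Riley-type SeO2-catalysed allylic hydroxylation (ene reaction, then [2,3]-sigmatropic shift) should oxidise the (E)-methyl of the terminal, most accessible trisubstituted alkene and give the (E)-allylic alcohol, the alkene next to the silyloxymethyl group being deactivated.

**Step 3**
Reactants: 3 (2E,6E,10E)-12-[(tert-butyldimethylsilyl)oxy]-2,6,10-trimethyldodeca-2,6,10-trien-1-ol
Product: 4 {[(2E,6E,10E)-12-bromo-3,7,11-trimethyldodeca-2,6,10-trien-1-yl]oxy}(tert-butyl)dimethylsilane
Conditions: CBr4, PPh3, CH2Cl2, 0 °C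
Reagents that add atoms: carbon tetrabromide, BrC(Br)(Br)Br
Why: The Appel reaction converts the primary allylic alcohol into the bromide under neutral conditions, without allylic transposition or loss of alkene geometry.

**Step 4**
Reactants: 4 {[(2E,6E,10E)-12-bromo-3,7,11-trimethyldodeca-2,6,10-trien-1-yl]oxy}(tert-butyl)dimethylsilane; 5 methyl phenyl sulfone
Product: 7 tert-butyl(dimethyl){[(2E,6E,10E)-3,7,11-trimethyl-13-(phenylsulfonyl)trideca-2,6,10-trien-1-yl]oxy}silane, via (phenylsulfonyl)methyllithium 6 (not isolated)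
Conditions: 5 (2.5 equiv), n-BuLi (2.4 equiv), THF, −78 °C; then 4, −78 → −20 °C
Reagents that add atoms: none
Why: SN2 alkylation of the α-sulfonyl carbanion by the primary allylic bromide adds the future C14 with its sulfone, the excess of carbanion suppressing double alkylation.

**Step 5**
Reactants: 7 tert-butyl(dimethyl){[(2E,6E,10E)-3,7,11-trimethyl-13-(phenylsulfonyl)trideca-2,6,10-trien-1-yl]oxy}silane
Product: 8 (2E,6E,10E)-3,7,11-trimethyl-13-(phenylsulfonyl)trideca-2,6,10-trien-1-ol
Conditions: Bu4NF, THF, 0 °C → rt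
Reagents that add atoms: none
Why: Fluoride-induced desilylation frees the allylic alcohol; the sulfone and the alkenes are inert.

**Step 6**
Reactants: 8 (2E,6E,10E)-3,7,11-trimethyl-13-(phenylsulfonyl)trideca-2,6,10-trien-1-ol
Product: 9 (2E,6E,10E)-1-chloro-3,7,11-trimethyl-13-(phenylsulfonyl)trideca-2,6,10-triene
Conditions: NCS, Me2S, CH2Cl2, −40 → 0 °C
Reagents that add atoms: N-chlorosuccinimide, O=C1CCC(=O)N1Cl
Why: Corey–Kim chlorination turns the allylic alcohol into the primary allylic chloride without rearrangement or E/Z erosion, as it does for farnesol itself.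

**Step 7**
Reactants: 9 (2E,6E,10E)-1-chloro-3,7,11-trimethyl-13-(phenylsulfonyl)trideca-2,6,10-triene; 10 propargyl alcohol
Product: 12 (2E,5E,9E,13E)-2,6,10,14-tetramethyl-16-(phenylsulfonyl)hexadeca-2,5,9,13-tetraen-1-ol, via (E)-alkenylalane 11 (not isolated)
Conditions: 10 (1.5 equiv), AlMe3 (4.5 equiv), Cp2ZrCl2 (0.4 equiv), (CH2Cl)2, 0 °C → rt; then 9, Pd(PPh3)4 (5 mol %), THF, rt
Reagents that add atoms: trimethylaluminium, C[Al](C)C
Why: Negishi zirconium-catalysed methylalumination adds methyl (C16) and aluminium syn across the alkyne with aluminium on the terminal carbon, and the cross-coupling with the allylic chloride, catalysed by zerovalent palladium, should join C1 to C2 at the primary allyl terminus with retention of both alkene geometries, so that the C2 arm lies cis to the methyl.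

**Step 8**
Reactants: 12 (2E,5E,9E,13E)-2,6,10,14-tetramethyl-16-(phenylsulfonyl)hexadeca-2,5,9,13-tetraen-1-ol
Product: 13 [(2S,3S)-2-methyl-3-[(2E,6E,10E)-3,7,11-trimethyl-13-(phenylsulfonyl)trideca-2,6,10-trien-1-yl]oxiran-2-yl]methanol
Conditions: Ti(OiPr)4 (10 mol %), diisopropyl (2R,3R)-tartrate (12 mol %), t-BuOOH (2 equiv), 4 Å molecular sieves, CH2Cl2, −20 °C
Reagents that add atoms: tert-butyl hydroperoxide, CC(C)(C)OO
Why: Sharpless asymmetric epoxidation acts only on the allylic alcohol, and the titanium–tartrate complex delivers oxygen to a single face, setting both epoxide centres (C15 and C1) by reagent control while the three isolated alkenes stay untouched.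

**Step 9**
Reactants: 13 [(2S,3S)-2-methyl-3-[(2E,6E,10E)-3,7,11-trimethyl-13-(phenylsulfonyl)trideca-2,6,10-trien-1-yl]oxiran-2-yl]methanol
Product: 14 tert-butyl(dimethyl){[(2S,3S)-2-methyl-3-[(2E,6E,10E)-3,7,11-trimethyl-13-(phenylsulfonyl)trideca-2,6,10-trien-1-yl]oxiran-2-yl]methoxy}silane
Conditions: TBSCl, imidazole, DMF, 0 °C → rt
Reagents that add atoms: tert-butyldimethylsilyl chloride, CC(C)(C)[Si](C)(C)Cl
Why: Silylation of the primary hydroxyl removes the only acidic O–H and blocks Payne rearrangement of the epoxide under the basic conditions of step 10.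

**Step 10**
Reactants: 14 tert-butyl(dimethyl){[(2S,3S)-2-methyl-3-[(2E,6E,10E)-3,7,11-trimethyl-13-(phenylsulfonyl)trideca-2,6,10-trien-1-yl]oxiran-2-yl]methoxy}silane
Product: 16 (2R)-1-[(tert-butyldimethylsilyl)oxy]-2-[(1R,3E,7E,11E)-4,8,12-trimethyl-14-(phenylsulfonyl)cyclotetradeca-3,7,11-trien-1-yl]propan-2-ol (C14 epimers), via C14-lithiated sulfone 15 (not isolated)
Conditions: LiN(iPr)2 (1.1 equiv), THF, 0.002 M, −78 °C, 30 min; then −78 → 25 °C, 12 h
Reagents that add atoms: none
Why: LiN(iPr)2 removes a C14–H next to the sulfonyl group at −78 °C and, on warming, the lithiated carbon attacks epoxide carbon C1 from the side opposite the C1–O bond (SN2), so that the C1–C14 bond forms while the oxygen stays on C15 as the lithium alkoxide. The closest known reaction type is the intramolecular opening of a trisubstituted epoxide at its secondary carbon by a sulfur-stabilised carbanion, an established closure of fourteen-membered cembranoid rings; here the carbanion is a plain, non-allylic α-sulfonyl one, which needs a base of the strength of LiN(iPr)2 but has no α/γ ambiguity. The fourteen-membered ring closes in the 14-exo-tet mode, the breaking C1–O bond lying outside the new ring. C1 is fixed by inversion of the epoxide centre made in step 8 and C15 keeps its C–O bond, so both centres trace back to the tartrate, while the sulfone-bearing C14 forms as an epimer mixture that step 11 erases. The step needs attack at C1 and not at C15, which the fully substituted C15 (and the 15-endo path it would require) excludes, and ring closure in preference to oligomerisation, which the high dilution and the three rigid (E)-trisubstituted alkenes should favour. The C17 silyl ether prevents Payne rearrangement, and the isolated alkenes are inert to the base.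

**Step 11**
Reactants: 16 (2R)-1-[(tert-butyldimethylsilyl)oxy]-2-[(1R,3E,7E,11E)-4,8,12-trimethyl-14-(phenylsulfonyl)cyclotetradeca-3,7,11-trien-1-yl]propan-2-ol (C14 epimers)
Product: 17 (2R)-1-[(tert-butyldimethylsilyl)oxy]-2-[(1R,3E,7E,11E)-4,8,12-trimethylcyclotetradeca-3,7,11-trien-1-yl]propan-2-ol
Conditions: Mg turnings (excess), HgCl2 (cat.), MeOH–THF, 25 → 50 °C
Reagents that add atoms: none
Why: Single-electron-transfer reductive desulfonylation by magnesium in methanol replaces the C14 sulfonyl group by hydrogen and so merges the epimers; the γ-hydroxyl cannot eliminate, and the silyl ether and unconjugated alkenes should survive.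

**Step 12**
Reactants: 17 (2R)-1-[(tert-butyldimethylsilyl)oxy]-2-[(1R,3E,7E,11E)-4,8,12-trimethylcyclotetradeca-3,7,11-trien-1-yl]propan-2-ol
Product: 18 (2R)-2-[(1R,3E,7E,11E)-4,8,12-trimethylcyclotetradeca-3,7,11-trien-1-yl]propane-1,2-diol
Conditions: Bu4NF, THF, rt
Reagents that add atoms: none
Why: Fluoride-induced desilylation uncovers the C17 hydroxyl and gives the primary/tertiary 1,2-diol.

**Step 13**
Reactants: 18 (2R)-2-[(1R,3E,7E,11E)-4,8,12-trimethylcyclotetradeca-3,7,11-trien-1-yl]propane-1,2-diol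
Product: 20 (2R)-2-methyl-2-[(1R,3E,7E,11E)-4,8,12-trimethylcyclotetradeca-3,7,11-trien-1-yl]oxirane, via primary tosylate 19 (not isolated)
Conditions: TsCl (1.2 equiv), Et3N, DMAP (cat.), CH2Cl2, 0 °C; then K2CO3, MeOH, rt
Reagents that add atoms: none
Why: Selective sulfonylation of the primary hydroxyl followed by intramolecular Williamson closure (3-exo-tet) by the C15 alkoxide gives the C15–C17 epoxide; C15 keeps its C–O bond and hence its configuration.

**Step 14**
Reactants: 21 geranyl bromide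
Product: 22 {[(2E)-3,7-dimethylocta-2,6-dien-1-yl]sulfonyl}benzene (geranyl phenyl sulfone)
Conditions: PhSO2Na, DMF, rt
Reagents that add atoms: sodium benzenesulfinate, [Na+].[O-]S(=O)c1ccccc1
Why: S-alkylation of the sulfinate by the primary allylic bromide (SN2) gives the allylic sulfone with the (E)-alkene unchanged.

**Step 15**
Reactants: 20 (2R)-2-methyl-2-[(1R,3E,7E,11E)-4,8,12-trimethylcyclotetradeca-3,7,11-trien-1-yl]oxirane; 22 geranyl phenyl sulfone
Product: 24 (2S,5E)-6,10-dimethyl-4-(phenylsulfonyl)-2-[(1R,3E,7E,11E)-4,8,12-trimethylcyclotetradeca-3,7,11-trien-1-yl]undeca-5,9-dien-2-ol (C4 epimers), via lithiated geranyl phenyl sulfone 23 (not isolated)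
Conditions: 22 (2.2 equiv), n-BuLi (2.1 equiv), THF, −78 °C; then 20, DMPU, −78 → 0 °C
Reagents that add atoms: none
Why: The lithiated allylic sulfone opens the 2,2-disubstituted epoxide through its α-carbon at the unsubstituted carbon C17 (SN2), leaving the C15–O bond and its configuration untouched; the new sulfone-bearing centre forms as an epimer mixture that step 16 removes.

**Step 16**
Reactants: 24 (2S,5E)-6,10-dimethyl-4-(phenylsulfonyl)-2-[(1R,3E,7E,11E)-4,8,12-trimethylcyclotetradeca-3,7,11-trien-1-yl]undeca-5,9-dien-2-ol (C4 epimers)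
Product: 25 colleterpenol, (2S,5E)-6,10-dimethyl-2-[(1R,3E,7E,11E)-4,8,12-trimethylcyclotetradeca-3,7,11-trien-1-yl]undeca-5,9-dien-2-ol
Conditions: Pd(dppp)Cl2 (5 mol %), LiBHEt3 (4 equiv), THF, 0 °C → rt
Reagents that add atoms: none
Why: Palladium-catalysed reductive desulfonylation of the allylic sulfone (ionisation by zerovalent palladium to a π-allyl complex, then hydride transfer to the less substituted terminus) should replace the sulfonyl group by hydrogen while the trisubstituted (E)-alkene stays in place; the unactivated ring alkenes and the tertiary alkoxide do not react.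

**Compound list**

1 | (2E,6E)-farnesol | CC(C)=CCC/C(C)=C/CC/C(C)=C/CO | starting material
2 | tert-butyl(dimethyl){[(2E,6E)-3,7,11-trimethyldodeca-2,6,10-trien-1-yl]oxy}silane | CC(C)=CCC/C(C)=C/CC/C(C)=C/CO[Si](C)(C)C(C)(C)C | intermediate
3 | (2E,6E,10E)-12-[(tert-butyldimethylsilyl)oxy]-2,6,10-trimethyldodeca-2,6,10-trien-1-ol | CC(C)(C)[Si](C)(C)OC/C=C(\C)CC/C=C(\C)CC/C=C(\C)CO | intermediate
4 | {[(2E,6E,10E)-12-bromo-3,7,11-trimethyldodeca-2,6,10-trien-1-yl]oxy}(tert-butyl)dimethylsilane | CC(C)(C)[Si](C)(C)OC/C=C(\C)CC/C=C(\C)CC/C=C(\C)CBr | intermediate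
5 | methyl phenyl sulfone | CS(=O)(=O)c1ccccc1 | starting material
6 | (phenylsulfonyl)methyllithium | [Li]CS(=O)(=O)c1ccccc1 | intermediate (not isolated)
7 | tert-butyl(dimethyl){[(2E,6E,10E)-3,7,11-trimethyl-13-(phenylsulfonyl)trideca-2,6,10-trien-1-yl]oxy}silane | CC(C)(C)[Si](C)(C)OC/C=C(\C)CC/C=C(\C)CC/C=C(\C)CCS(=O)(=O)c1ccccc1 | intermediate
8 | (2E,6E,10E)-3,7,11-trimethyl-13-(phenylsulfonyl)trideca-2,6,10-trien-1-ol | OC/C=C(\C)CC/C=C(\C)CC/C=C(\C)CCS(=O)(=O)c1ccccc1 | intermediate
9 | (2E,6E,10E)-1-chloro-3,7,11-trimethyl-13-(phenylsulfonyl)trideca-2,6,10-triene | ClC/C=C(\C)CC/C=C(\C)CC/C=C(\C)CCS(=O)(=O)c1ccccc1 | intermediate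
10 | propargyl alcohol | C#CCO | starting material
11 | (E)-alkenylalane, dimethyl{(E)-3-[(dimethylalumanyl)oxy]-2-methylprop-1-en-1-yl}alumane | C[Al](C)/C=C(\C)CO[Al](C)C | intermediate (not isolated)
12 | (2E,5E,9E,13E)-2,6,10,14-tetramethyl-16-(phenylsulfonyl)hexadeca-2,5,9,13-tetraen-1-ol | OC/C(C)=C/C/C=C(\C)CC/C=C(\C)CC/C=C(\C)CCS(=O)(=O)c1ccccc1 | intermediate
13 | [(2S,3S)-2-methyl-3-[(2E,6E,10E)-3,7,11-trimethyl-13-(phenylsulfonyl)trideca-2,6,10-trien-1-yl]oxiran-2-yl]methanol | OC[C@]1(C)O[C@H]1C/C=C(\C)CC/C=C(\C)CC/C=C(\C)CCS(=O)(=O)c1ccccc1 | intermediate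
14 | tert-butyl(dimethyl){[(2S,3S)-2-methyl-3-[(2E,6E,10E)-3,7,11-trimethyl-13-(phenylsulfonyl)trideca-2,6,10-trien-1-yl]oxiran-2-yl]methoxy}silane (precursor of the key step) | CC(C)(C)[Si](C)(C)OC[C@]1(C)O[C@H]1C/C=C(\C)CC/C=C(\C)CC/C=C(\C)CCS(=O)(=O)c1ccccc1 | intermediate
15 | C14-lithiated sulfone derived from 14 | CC(C)(C)[Si](C)(C)OC[C@]1(C)O[C@H]1C/C=C(\C)CC/C=C(\C)CC/C=C(\C)CC([Li])S(=O)(=O)c1ccccc1 | intermediate (not isolated)
16 | (2R)-1-[(tert-butyldimethylsilyl)oxy]-2-[(1R,3E,7E,11E)-4,8,12-trimethyl-14-(phenylsulfonyl)cyclotetradeca-3,7,11-trien-1-yl]propan-2-ol, C14 epimers (product of the key step) | CC(C)(C)[Si](C)(C)OC[C@](C)(O)[C@H]1C/C=C(\C)CC/C=C(\C)CC/C=C(\C)CC1S(=O)(=O)c1ccccc1 | intermediate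
17 | (2R)-1-[(tert-butyldimethylsilyl)oxy]-2-[(1R,3E,7E,11E)-4,8,12-trimethylcyclotetradeca-3,7,11-trien-1-yl]propan-2-ol | CC(C)(C)[Si](C)(C)OC[C@](C)(O)[C@H]1C/C=C(\C)CC/C=C(\C)CC/C=C(\C)CC1 | intermediate
18 | (2R)-2-[(1R,3E,7E,11E)-4,8,12-trimethylcyclotetradeca-3,7,11-trien-1-yl]propane-1,2-diol | OC[C@](C)(O)[C@H]1C/C=C(\C)CC/C=C(\C)CC/C=C(\C)CC1 | intermediate
19 | (2R)-2-hydroxy-2-[(1R,3E,7E,11E)-4,8,12-trimethylcyclotetradeca-3,7,11-trien-1-yl]propyl 4-methylbenzenesulfonate | Cc1ccc(cc1)S(=O)(=O)OC[C@](C)(O)[C@H]1C/C=C(\C)CC/C=C(\C)CC/C=C(\C)CC1 | intermediate (not isolated)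
20 | (2R)-2-methyl-2-[(1R,3E,7E,11E)-4,8,12-trimethylcyclotetradeca-3,7,11-trien-1-yl]oxirane | C[C@]1(CO1)[C@H]2C/C=C(\C)CC/C=C(\C)CC/C=C(\C)CC2 | intermediate
21 | geranyl bromide | CC(C)=CCC/C(C)=C/CBr | starting material
22 | geranyl phenyl sulfone, {[(2E)-3,7-dimethylocta-2,6-dien-1-yl]sulfonyl}benzene | CC(C)=CCC/C(C)=C/CS(=O)(=O)c1ccccc1 | intermediate
23 | lithiated geranyl phenyl sulfone | CC(C)=CCC/C(C)=C/C([Li])S(=O)(=O)c1ccccc1 | intermediate (not isolated)
24 | (2S,5E)-6,10-dimethyl-4-(phenylsulfonyl)-2-[(1R,3E,7E,11E)-4,8,12-trimethylcyclotetradeca-3,7,11-trien-1-yl]undeca-5,9-dien-2-ol, C4 epimers | CC(C)=CCC/C(C)=C/C(C[C@](C)(O)[C@H]1C/C=C(\C)CC/C=C(\C)CC/C=C(\C)CC1)S(=O)(=O)c1ccccc1 | intermediate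
25 | colleterpenol, (2S,5E)-6,10-dimethyl-2-[(1R,3E,7E,11E)-4,8,12-trimethylcyclotetradeca-3,7,11-trien-1-yl]undeca-5,9-dien-2-ol | CC(C)=CCC/C(C)=C/CC[C@](C)(O)[C@H]1C/C=C(\C)CC/C=C(\C)CC/C=C(\C)CC1 | target

**Total step count:** 16.
**Longest linear sequence:** 15 steps (steps 1–13, 15 and 16, from farnesol 1); step 14 is a one-step side branch.

**Steps most likely to fail**

1. Step 10 (macrocyclisation). Attack at C1, which sits next to the fully substituted C15, may be slow enough that intermolecular epoxide opening (oligomerisation) or base-induced isomerisation of the epoxide to an allylic alcohol takes over. The fallback sets out from farnesol 1 and comes back at 16: the C1–C14 bond is made intermolecularly and the ring is closed at C13–C14 by the well-established alkylation of an α-sulfonyl carbanion with an allylic bromide. Farnesol 1 would be chlorinated (NCS, Me2S) to (2E,6E)-farnesyl chloride F1 and coupled with alane 11 under Pd(PPh3)4 to (2E,5E,9E)-2,6,10,14-tetramethylpentadeca-2,5,9,13-tetraen-1-ol F2. Sharpless epoxidation as in step 8 would give the (2S,3S)-epoxy alcohol F3, and silylation its tert-butyldimethylsilyl ether F4. An excess of (phenylsulfonyl)methyllithium 6 in THF–DMPU (−78 → 25 °C) would open F4 at C1 with inversion to the acyclic hydroxy sulfone F5. SeO2-catalysed hydroxylation of the terminal (E)-methyl (t-BuOOH) would give the allylic alcohol F6, and CBr4/PPh3 the allylic bromide F7. Slow addition of F7 to LiN(iPr)2 (2.2 equiv) in dilute THF at −20 °C would then alkylate the α-sulfonyl carbon intramolecularly and deliver 16.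

2. Step 7 (carboalumination and allylation). Imperfect regiocontrol in the methylalumination, competing methyl transfer from the excess AlMe3, or scrambling at the allyl terminus (attack at the tertiary carbon, E/Z loss) during the coupling would erode the geometry on which the C1/C15 relationship depends. The fallback sets out from propargyl alcohol 10 and comes back at 12: the vinyl unit is isolated and purified before a Stille coupling. Alane 11 would be quenched with iodine to (E)-3-iodo-2-methylprop-2-en-1-ol F8, which hexamethylditin and Pd(PPh3)4 would convert into (E)-2-methyl-3-(trimethylstannyl)prop-2-en-1-ol F9. Stille coupling of F9 with chloride 9 (Pd2(dba)3, AsPh3, THF, 50 °C) would give 12.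

3. Step 15 (side-chain attachment). Slow attack of the stabilised allylic sulfonyl carbanion at C17, which is flanked by the fully substituted C15, could let proton transfer or reaction through the γ-carbon of the allyl anion compete. The fallback sets out from epoxide 20 and geranyl bromide 21 and comes back at 25 by a Biellmann coupling with the more nucleophilic sulfide carbanion. Geranyl bromide 21 and PhSNa would give geranyl phenyl sulfide F10. Its lithio derivative F11 (n-BuLi, DABCO, THF, −78 → −20 °C) would open 20 at C17 to the hydroxy sulfide F12. Dissolving-metal cleavage of the allylic C–S bond (Li, EtNH2, −78 °C) would give 25 directly.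

**Further compounds**

F1 | step 10 | (2E,6E)-farnesyl chloride, (2E,6E)-1-chloro-3,7,11-trimethyldodeca-2,6,10-triene | CC(C)=CCC/C(C)=C/CC/C(C)=C/CCl
F2 | step 10 | (2E,5E,9E)-2,6,10,14-tetramethylpentadeca-2,5,9,13-tetraen-1-ol | CC(C)=CCC/C(C)=C/CC/C(C)=C/C/C=C(\C)CO
F3 | step 10 | [(2S,3S)-2-methyl-3-[(2E,6E)-3,7,11-trimethyldodeca-2,6,10-trien-1-yl]oxiran-2-yl]methanol | OC[C@]1(C)O[C@H]1C/C=C(\C)CC/C=C(\C)CCC=C(C)C
F4 | step 10 | tert-butyl(dimethyl){[(2S,3S)-2-methyl-3-[(2E,6E)-3,7,11-trimethyldodeca-2,6,10-trien-1-yl]oxiran-2-yl]methoxy}silane | CC(C)(C)[Si](C)(C)OC[C@]1(C)O[C@H]1C/C=C(\C)CC/C=C(\C)CCC=C(C)C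
F5 | step 10 | (2R,3R,5E,9E)-1-[(tert-butyldimethylsilyl)oxy]-2,6,10,14-tetramethyl-3-[(phenylsulfonyl)methyl]pentadeca-5,9,13-trien-2-ol | CC(C)(C)[Si](C)(C)OC[C@](C)(O)[C@H](CS(=O)(=O)c1ccccc1)C/C=C(\C)CC/C=C(\C)CCC=C(C)C
F6 | step 10 | (2E,6E,10E,13R,14R)-15-[(tert-butyldimethylsilyl)oxy]-2,6,10,14-tetramethyl-13-[(phenylsulfonyl)methyl]pentadeca-2,6,10-triene-1,14-diol | CC(C)(C)[Si](C)(C)OC[C@](C)(O)[C@H](CS(=O)(=O)c1ccccc1)C/C=C(\C)CC/C=C(\C)CC/C=C(\C)CO
F7 | step 10 | (2R,3R,5E,9E,13E)-15-bromo-1-[(tert-butyldimethylsilyl)oxy]-2,6,10,14-tetramethyl-3-[(phenylsulfonyl)methyl]pentadeca-5,9,13-trien-2-ol | CC(C)(C)[Si](C)(C)OC[C@](C)(O)[C@H](CS(=O)(=O)c1ccccc1)C/C=C(\C)CC/C=C(\C)CC/C=C(\C)CBr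
F8 | step 7 | (E)-3-iodo-2-methylprop-2-en-1-ol | OC/C(C)=C/I
F9 | step 7 | (E)-2-methyl-3-(trimethylstannyl)prop-2-en-1-ol | OC/C(C)=C/[Sn](C)(C)C
F10 | step 15 | geranyl phenyl sulfide, {[(2E)-3,7-dimethylocta-2,6-dien-1-yl]sulfanyl}benzene | CC(C)=CCC/C(C)=C/CSc1ccccc1
F11 | step 15 | lithiated geranyl phenyl sulfide | CC(C)=CCC/C(C)=C/C([Li])Sc1ccccc1
F12 | step 15 | (2S,5E)-6,10-dimethyl-4-(phenylsulfanyl)-2-[(1R,3E,7E,11E)-4,8,12-trimethylcyclotetradeca-3,7,11-trien-1-yl]undeca-5,9-dien-2-ol, C4 epimers | CC(C)=CCC/C(C)=C/C(C[C@](C)(O)[C@H]1C/C=C(\C)CC/C=C(\C)CC/C=C(\C)CC1)Sc1ccccc1
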